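## Plan

- **Cuts:** the prenyl C=C is cut first (Wittig), then the two bonds made together in the key step, C6–C(phenyl) and C1–C2. The open chain is then cut at the enone C1=C6 (cross-metathesis), at C4–C5 (Stille) and at the thioester C=C (Wittig). The pyran ring goes back to the acetophenone and 3-methylbut-2-enal.
- **Enabling feature:** in the cyclohexene (C1 aroyl, C2 prenyl, C3 methyl, C3=C4, C5 methylene, C6 phenyl), C6 is β and C1 is α to the aryl ketone, and C2 carries a CH2–C branch. The ring therefore maps onto an aryl enone C1=C6 linked through C5 and a (Z)-C3=C4 alkene to an unsaturated thioester whose β-carbon is C2.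
- **Forward order:** the pyran ring of the chromene is closed first and the acetyl group is turned into a vinyl ketone. A (Z)-iodo dienyl thioester from propargyl alcohol is allylated and joined to the vinyl ketone by cross-metathesis. The cyclohexene ring closes last, in the rhodium step, followed by thioester → aldehyde → prenyl and MOM removal.
- **Stereochemistry:** C6 comes from (S)-BINAP on rhodium. C2 and C1 follow from C6 during ring closure (C2 branch pseudoaxial by allylic strain with the C3 methyl, aroyl equatorial). The (Z)-C3=C4 geometry comes from anti-carbomagnesiation, the (E)-alkenes from Wittig olefination and metathesis.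

Key step: step 9

Assumption: S-ethyl (triphenylphosphoranylidene)thioacetate is used as a purchased stabilised ylide, and (S)-BINAP is chosen on the expectation that the acyclic (E)-enone follows the usual facial sense of rhodium/BINAP arylation; the antipodal ligand would be used should C6 emerge as 6S.

Notation: Ar = 5-methoxy-7-(methoxymethoxy)-2,2-dimethyl-2H-chromen-8-yl. Ring locants C1–C6 are those of the target cyclohexene as defined above.

## Route

Step 1
Reactants: 1 2',6'-dihydroxy-4'-methoxyacetophenone; 2 3-methylbut-2-enal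
Product: 4 1-(7-hydroxy-5-methoxy-2,2-dimethyl-2H-chromen-8-yl)ethan-1-one, via quinone methide 3 (not isolated)
Conditions: 2 (1.2 equiv), ethylenediammonium diacetate (10 mol%), xylene, 140 °C
Reagents that add atoms: none
Why: Amine-salt-catalysed Knoevenagel-type condensation at the ring carbon between OH and OMe, followed by oxa-6π electrocyclisation of the o-quinone methide, should close the 2,2-dimethylpyran ring, and the mirror symmetry of 1 allows only one chromene.

Step 2
Reactants: 4 1-(7-hydroxy-5-methoxy-2,2-dimethyl-2H-chromen-8-yl)ethan-1-one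
Product: 5 1-Ar-ethan-1-one (MOM ether of 4)
Conditions: NaH, MOMCl, DMF, 0 °C → rt
Reagents that add atoms: chloromethyl methyl ether, COCCl
Why: Williamson O-alkylation of the sodium phenoxide, which NaH forms in preference to the ketone enolate, should cap the chelated phenol so that it cannot add to the enone made later.

Step 3
Reactants: 5 1-Ar-ethan-1-one
Product: 7 3-(dimethylamino)-1-Ar-propan-1-one, via lithium enolate 6 (not isolated)
Conditions: LiN(SiMe3)2, THF, −78 °C; Me2N=CH2+ I−, −78 °C → rt
Reagents that add atoms: dimethyl(methylidene)ammonium iodide (Eschenmoser's salt), C=[N+](C)C.[I-]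
Why: Mannich aminomethylation of the kinetic lithium enolate with a preformed iminium salt should stop at the mono-adduct.

Step 4
Reactants: 7 3-(dimethylamino)-1-Ar-propan-1-one
Product: 9 1-Ar-prop-2-en-1-one (aryl vinyl ketone), via ammonium iodide 8 (not isolated)
Conditions: MeI, CH2Cl2, rt; aq. NaHCO3, rt; product used at once
Reagents that add atoms: none
Why: N-Methylation turns the amine into a leaving group, and E1cB (Hofmann-type) β-elimination under weak base should deliver the vinyl ketone.

Step 5
Reactants: 10 propargyl alcohol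
Product: 12 (Z)-3-iodo-2-methylprop-2-en-1-ol, via alkenylmagnesium chelate 11 (not isolated)
Conditions: MeMgBr (3 equiv), CuI (10 mol%), THF, −10 °C → rt; I2, −10 °C
Reagents that add atoms: methylmagnesium bromide, C[Mg]Br; iodine, II
Why: Copper-catalysed, alkoxide-directed anti-carbomagnesiation puts methyl on the inner alkyne carbon and magnesium on the terminus cis to CH2O, and iodinolysis with retention should give the (Z)-iodide.

Step 6
Reactants: 12 (Z)-3-iodo-2-methylprop-2-en-1-ol
Product: 14 S-ethyl (2E,4Z)-5-iodo-4-methylpenta-2,4-dienethioate, via iodo enal 13 (not isolated)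
Conditions: MnO2 (10 equiv), Ph3P=CHC(O)SEt (1.3 equiv), CH2Cl2, rt, dark
Reagents that add atoms: S-ethyl (triphenylphosphoranylidene)thioacetate, CCSC(=O)C=P(c1ccccc1)(c1ccccc1)c1ccccc1
Why: Tandem allylic oxidation–Wittig olefination traps the isomerisation-prone (Z)-enal as it forms, and the stabilised ylide should give the (E)-alkene.

Step 7
Reactants: 14 S-ethyl (2E,4Z)-5-iodo-4-methylpenta-2,4-dienethioate
Product: 15 S-ethyl (2E,4Z)-4-methylocta-2,4,7-trienethioate
Conditions: allylSnBu3, Pd2(dba)3 (2.5 mol%), AsPh3 (10 mol%), DMF, rt, dark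
Reagents that add atoms: allyltributylstannane, C=CC[Sn](CCCC)(CCCC)CCCC
Why: Stille coupling, in which oxidative addition of zerovalent palladium into the C–I bond and allyl transfer from tin proceed with retention of the (Z)-geometry, while the thioester C–S bond is not activated under copper-free conditions.

Step 8
Reactants: 9 1-Ar-prop-2-en-1-one; 15 S-ethyl (2E,4Z)-4-methylocta-2,4,7-trienethioate
Product: 16 S-ethyl (2E,4Z,7E)-9-Ar-4-methyl-9-oxonona-2,4,7-trienethioate
Conditions: 15 (1.5 equiv), second-generation Hoveyda–Grubbs catalyst (5 mol%), 1,4-benzoquinone (10 mol%), CH2Cl2, 35 °C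
Reagents that add atoms: none
Why: Olefin cross-metathesis of a terminal alkene with an electron-poor vinyl ketone is (E)-selective and should leave the trisubstituted, conjugated and chromene alkenes untouched, with benzoquinone suppressing Ru–H-induced migration of the skipped alkene.

Step 9
Reactants: 16 S-ethyl (2E,4Z,7E)-9-Ar-4-methyl-9-oxonona-2,4,7-trienethioate; 17 phenylboronic acid
Product: 18 S-ethyl 2-[(1S,5R,6R)-6-(Ar-carbonyl)-2-methyl-5-phenylcyclohex-2-en-1-yl]ethanethioate (ring locants: 1R,2S,6R)
Conditions: [Rh(OH)((S)-binap)]2 (3 mol%), PhB(OH)2 (2 equiv), dioxane–H2O (20:1), 35 °C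
Reagents that add atoms: none
Why: Transmetalation of 17 with the Rh–OH complex gives a Rh–Ph species that inserts the aryl enone C1=C6 of 16, forming C6–phenyl and an oxa-π-allyl (Z)-Rh enolate that adds through C1 to C2 of the unsaturated thioester, after which water protonates the thioester enolate and regenerates Rh–OH. The closest known reaction type is the rhodium-catalysed tandem conjugate arylation–Michael cyclisation of arylboronic acids with tethered bis-acceptors, together with its aldol counterpart. The cyclohexene closes in a 6-exo-trig mode in which the preset (Z)-C3=C4 alkene becomes the ring alkene. C6 is fixed by the (S)-BINAP ligand on rhodium; C2 by developing allylic 1,2-strain with the C3 methyl, which keeps the CH2C(O)SEt branch pseudoaxial and hence trans to the equatorial phenyl; and C1 by chair-like closure of the (Z)-enolate with H1 anti to H6, which leaves the aroyl group equatorial, trans to phenyl and cis to the C2 branch. The step needs phenyl transfer to the aryl enone and not to the dienyl thioester, which the more electrophilic, unhindered ketone-activated alkene secures against a thioester acceptor whose β-carbon C2 adjoins the fully substituted C3, and it needs ring closure to outrun protonolysis, which the low water content and the (Z)-alkene-preorganised six-atom tether secure. The neutral, base-free preformed hydroxo catalyst at 35 °C spares the doubly allylic C5 methylene and avoids a racemic background from cod-ligated rhodium.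

Step 10
Reactants: 18 S-ethyl 2-[(1S,5R,6R)-6-(Ar-carbonyl)-2-methyl-5-phenylcyclohex-2-en-1-yl]ethanethioate
Product: 19 2-[(1S,5R,6R)-6-(Ar-carbonyl)-2-methyl-5-phenylcyclohex-2-en-1-yl]acetaldehyde
Conditions: Et3SiH (3 equiv), 10% Pd/C (5 mol%), acetone, rt
Reagents that add atoms: none
Why: Fukuyama reduction, in which palladium inserts into the thioester C–S bond and silane delivers hydride, should give the aldehyde without touching the hindered aryl ketone or the stereocentres.

Step 11
Reactants: 19 2-[(1S,5R,6R)-6-(Ar-carbonyl)-2-methyl-5-phenylcyclohex-2-en-1-yl]acetaldehyde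
Product: 20 Ar[(1R,2S,6R)-3-methyl-2-(3-methylbut-2-en-1-yl)-6-phenylcyclohex-3-en-1-yl]methanone
Conditions: i-PrPPh3+ I− (1.5 equiv), n-BuLi (1.4 equiv), THF, 0 °C; 19, −78 °C → 0 °C
Reagents that add atoms: isopropyltriphenylphosphonium iodide, CC(C)[P+](c1ccccc1)(c1ccccc1)c1ccccc1.[I-]
Why: Wittig olefination with the non-stabilised isopropylidene ylide is fast at the unhindered aldehyde, whereas the doubly ortho-substituted, α-branched aryl ketone should be too hindered to add the ylide or to be enolised at low temperature, so C1 should stay intact.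

Step 12
Reactants: 20 Ar[(1R,2S,6R)-3-methyl-2-(3-methylbut-2-en-1-yl)-6-phenylcyclohex-3-en-1-yl]methanone
Product: 21 (7-hydroxy-5-methoxy-2,2-dimethyl-2H-chromen-8-yl)[(1R,2S,6R)-3-methyl-2-(3-methylbut-2-en-1-yl)-6-phenylcyclohex-3-en-1-yl]methanone (CNP0307644.1)
Conditions: 3 M aq. HCl, MeOH–THF, rt
Reagents that add atoms: none
Why: Acid-catalysed acetal methanolysis of the MOM ether, assisted by the ortho carbonyl, should free the chelated phenol under conditions mild enough for the chromene and the trisubstituted alkenes, and no stereocentre is involved.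

## Compound list

1 | 2',6'-dihydroxy-4'-methoxyacetophenone | CC(=O)c1c(O)cc(OC)cc1O | starting material
2 | 3-methylbut-2-enal | CC(C)=CC=O | starting material
3 | 2-acetyl-3-hydroxy-5-methoxy-6-(3-methylbut-2-en-1-ylidene)cyclohexa-2,4-dien-1-one (o-quinone methide) | CC(=O)C1=C(O)C=C(OC)C(=CC=C(C)C)C1=O | intermediate (not isolated)
4 | 1-(7-hydroxy-5-methoxy-2,2-dimethyl-2H-chromen-8-yl)ethan-1-one | CC(=O)c1c(O)cc(OC)c2c1OC(C)(C)C=C2 | intermediate
5 | 1-[5-methoxy-7-(methoxymethoxy)-2,2-dimethyl-2H-chromen-8-yl]ethan-1-one | CC(=O)c1c(OCOC)cc(OC)c2c1OC(C)(C)C=C2 | intermediate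
6 | lithium 1-[5-methoxy-7-(methoxymethoxy)-2,2-dimethyl-2H-chromen-8-yl]ethen-1-olate | [Li]OC(=C)c1c(OCOC)cc(OC)c2c1OC(C)(C)C=C2 | intermediate (not isolated)
7 | 3-(dimethylamino)-1-[5-methoxy-7-(methoxymethoxy)-2,2-dimethyl-2H-chromen-8-yl]propan-1-one | CN(C)CCC(=O)c1c(OCOC)cc(OC)c2c1OC(C)(C)C=C2 | intermediate
8 | 3-[5-methoxy-7-(methoxymethoxy)-2,2-dimethyl-2H-chromen-8-yl]-N,N,N-trimethyl-3-oxopropan-1-aminium iodide | C[N+](C)(C)CCC(=O)c1c(OCOC)cc(OC)c2c1OC(C)(C)C=C2.[I-] | intermediate (not isolated)
9 | 1-[5-methoxy-7-(methoxymethoxy)-2,2-dimethyl-2H-chromen-8-yl]prop-2-en-1-one | C=CC(=O)c1c(OCOC)cc(OC)c2c1OC(C)(C)C=C2 | intermediate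
10 | propargyl alcohol (prop-2-yn-1-ol) | C#CCO | starting material
11 | 4-methyl-2,5-dihydro-1,2-oxamagnesole (cyclic (Z)-alkenylmagnesium alkoxide) | CC1=C[Mg]OC1 | intermediate (not isolated)
12 | (Z)-3-iodo-2-methylprop-2-en-1-ol | OC/C(C)=C\I | intermediate
13 | (Z)-3-iodo-2-methylprop-2-enal | O=C/C(C)=C\I | intermediate (not isolated)
14 | S-ethyl (2E,4Z)-5-iodo-4-methylpenta-2,4-dienethioate | CCSC(=O)/C=C/C(C)=C\I | intermediate
15 | S-ethyl (2E,4Z)-4-methylocta-2,4,7-trienethioate | CCSC(=O)/C=C/C(C)=C\CC=C | intermediate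
16 | S-ethyl (2E,4Z,7E)-9-[5-methoxy-7-(methoxymethoxy)-2,2-dimethyl-2H-chromen-8-yl]-4-methyl-9-oxonona-2,4,7-trienethioate | COc1cc(OCOC)c(C(=O)/C=C/C/C=C(C)\C=C\C(=O)SCC)c2c1C=CC(C)(C)O2 | intermediate
17 | phenylboronic acid | OB(O)c1ccccc1 | starting material
18 | S-ethyl 2-[(1S,5R,6R)-6-{[5-methoxy-7-(methoxymethoxy)-2,2-dimethyl-2H-chromen-8-yl]carbonyl}-2-methyl-5-phenylcyclohex-2-en-1-yl]ethanethioate | COc1cc(OCOC)c(C(=O)[C@@H]2[C@H](CC(=O)SCC)C(C)=CC[C@H]2c2ccccc2)c2c1C=CC(C)(C)O2 | intermediate
19 | 2-[(1S,5R,6R)-6-{[5-methoxy-7-(methoxymethoxy)-2,2-dimethyl-2H-chromen-8-yl]carbonyl}-2-methyl-5-phenylcyclohex-2-en-1-yl]acetaldehyde | COc1cc(OCOC)c(C(=O)[C@@H]2[C@H](CC=O)C(C)=CC[C@H]2c2ccccc2)c2c1C=CC(C)(C)O2 | intermediate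
20 | [5-methoxy-7-(methoxymethoxy)-2,2-dimethyl-2H-chromen-8-yl][(1R,2S,6R)-3-methyl-2-(3-methylbut-2-en-1-yl)-6-phenylcyclohex-3-en-1-yl]methanone | COc1cc(OCOC)c(C(=O)[C@@H]2[C@H](CC=C(C)C)C(C)=CC[C@H]2c2ccccc2)c2c1C=CC(C)(C)O2 | intermediate
21 | (7-hydroxy-5-methoxy-2,2-dimethyl-2H-chromen-8-yl)[(1R,2S,6R)-3-methyl-2-(3-methylbut-2-en-1-yl)-6-phenylcyclohex-3-en-1-yl]methanone | COc1cc(O)c(C(=O)[C@@H]2[C@H](CC=C(C)C)C(C)=CC[C@H]2c2ccccc2)c2c1C=CC(C)(C)O2 | target

## Step count and risks

Total step count: 12. Longest linear sequence: 9 steps (steps 1–4 and 8–12, from 1); the propargyl alcohol branch (steps 5–7) joins at step 8.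

**Step 9.** The Rh enolate may be protonated by water before it closes onto C2, or the closure may discriminate poorly between the two faces at C2. The fallback separates the two events. From 16 and 17, the same [Rh(OH)((S)-binap)]2-catalysed phenylation is run in water-rich dioxane (1:1) so that the enolate is deliberately protonated, giving the open-chain S-ethyl (2E,4Z,7R)-9-Ar-4-methyl-9-oxo-7-phenylnona-2,4-dienethioate F1 with C6 already set. F1 is then cyclised by intramolecular Michael addition of the ketone enolate under reversible base catalysis (Cs2CO3, MeCN, rt), a 6-exo-trig closure under thermodynamic control that should favour the same equatorial phenyl, equatorial aroyl and pseudoaxial C2 branch. This returns to 18.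

**Step 8.** The Ru=CHR alkylidene formed at the terminal alkene of 15 may close onto the thioester-conjugated alkene of its own chain with extrusion of a cyclopentadiene, Ru–H species may move the skipped alkene into conjugation, and the vinyl ketone may oligomerise. The fallback forms C4–C5 last instead of C1=C6. From 9, cross-metathesis with excess allyl bromide (second-generation Hoveyda–Grubbs catalyst, CH2Cl2, 40 °C), a partner with no internal trap, should give (2E)-4-bromo-1-Ar-but-2-en-1-one F2. From 14, stannylation with (Bu3Sn)2 and Pd(PPh3)4 in toluene at 80 °C should give S-ethyl (2E,4Z)-4-methyl-5-(tributylstannyl)penta-2,4-dienethioate F3. Allyl–vinyl Stille coupling of F2 with F3 (Pd2(dba)3, AsPh3, THF, 40 °C) proceeds with retention at the (Z)-alkene and returns to 16.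

**Step 10.** Pd–H generated from the silane may saturate or shift the chromene alkene or the ring alkene, or reduction may run past the aldehyde. A lead-poisoned Pd/CaCO3 catalyst is the first adjustment. The fallback drops palladium: from 18, NaBH4 in EtOH–THF at 0 °C should reduce the thioester to the primary alcohol [(1R,2S,6R)-2-(2-hydroxyethyl)-3-methyl-6-phenylcyclohex-3-en-1-yl](Ar)methanone F4, the doubly ortho-substituted aryl ketone being expected to resist hydride. Oxidation of F4 with Dess–Martin periodinane buffered with NaHCO3 in CH2Cl2 then returns to 19.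

## Further compounds

F1 | step 9 | S-ethyl (2E,4Z,7R)-9-[5-methoxy-7-(methoxymethoxy)-2,2-dimethyl-2H-chromen-8-yl]-4-methyl-9-oxo-7-phenylnona-2,4-dienethioate | COc1cc(OCOC)c(C(=O)C[C@@H](C/C=C(C)\C=C\C(=O)SCC)c2ccccc2)c2c1C=CC(C)(C)O2
F2 | step 8 | (2E)-4-bromo-1-[5-methoxy-7-(methoxymethoxy)-2,2-dimethyl-2H-chromen-8-yl]but-2-en-1-one | BrC/C=C/C(=O)c1c(OCOC)cc(OC)c2c1OC(C)(C)C=C2
F3 | step 8 | S-ethyl (2E,4Z)-4-methyl-5-(tributylstannyl)penta-2,4-dienethioate | CCSC(=O)/C=C/C(C)=C\[Sn](CCCC)(CCCC)CCCC
F4 | step 10 | [(1R,2S,6R)-2-(2-hydroxyethyl)-3-methyl-6-phenylcyclohex-3-en-1-yl][5-methoxy-7-(methoxymethoxy)-2,2-dimethyl-2H-chromen-8-yl]methanone | COc1cc(OCOC)c(C(=O)[C@@H]2[C@H](CCO)C(C)=CC[C@H]2c2ccccc2)c2c1C=CC(C)(C)O2
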